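**Plan**

- Feature: ring B (the phenyl ring) carries only the chain, so its para carbon bears hydrogen alone. That carbon can come from nitromethane and take the place of the ring oxygen of a pyrylium holding the chain at C4; the nitro group is removed afterwards.
- Retrosynthetic cuts, in order: the para C–H of ring B (back to C–NO2); the two para–meta bonds of ring B; the bond from chain carbon C10 to C4 of the oxygen heterocycle; the bond from ring A (the 3,5-dimethoxyphenyl ring) to chain carbon C1.
- Forward order: the chain is joined to ring A (aryl Grignard reagent plus excess dibromide), then its terminus to the C4 carbonyl of a pyranone with ionisation to the pyrylium salt. Ring B, the only ring made, is closed next, and nitro is taken to amino and then to hydrogen.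
- Stereochemistry: the target has no stereocentre and no configured double bond. The only geometric demand, a cisoid dienal for ring closure, is met inside the key step.

Key step: step 3

Remark on the chemistry: chain carbons are counted C1 (on ring A) to C10 (on ring B), and the four starting materials are assumed to be commercial.

**Route**

Step 1
Reactants: 1 1-bromo-3,5-dimethoxybenzene; 2 1,10-dibromodecane
Product: 4 1-(10-bromodecyl)-3,5-dimethoxybenzene, via 3,5-dimethoxyphenylmagnesium bromide 3 (not isolated)
Conditions: Mg, THF, reflux; then added to 2 (4 equiv), Li2CuCl4 (3 mol%), THF, 0 °C to rt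
Reagents that add atoms: magnesium, [Mg] (kept only in intermediate 3, absent from 4)
Why: The copper-catalysed coupling of a Grignard reagent with a primary alkyl bromide (Kochi coupling) should join ring A to C1, and the excess of the symmetrical dibromide should keep the second C–Br bond unreacted.

Step 2
Reactants: 4 1-(10-bromodecyl)-3,5-dimethoxybenzene; 5 4H-pyran-4-one
Product: 8 4-[10-(3,5-dimethoxyphenyl)decyl]pyrylium tetrafluoroborate, via [10-(3,5-dimethoxyphenyl)decyl]magnesium bromide 6 (not isolated), via bromomagnesium 4-[10-(3,5-dimethoxyphenyl)decyl]-4H-pyran-4-olate 7 (not isolated)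
Conditions: Mg, THF, 40 °C; then 5, THF, −78 to 0 °C; then HBF4·OEt2 (3 equiv), Et2O, −20 to 0 °C
Reagents that add atoms: magnesium, [Mg] (kept only in intermediates 6 and 7); tetrafluoroboric acid (as diethyl etherate), [H+].F[B-](F)(F)F (supplies the counter-ion of 8)
Why: Grignard reagents add to the carbonyl carbon of 4H-pyran-4-ones as they do to vinylogous esters, and the tertiary carbinol ionises on acidification because the cation formed is the aromatic pyrylium (the classical pyranone-to-pyrylium synthesis).

Step 3
Reactants: 8 4-[10-(3,5-dimethoxyphenyl)decyl]pyrylium tetrafluoroborate; 9 nitromethane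
Product: 13 1,3-dimethoxy-5-[10-(4-nitrophenyl)decyl]benzene, via 4-[10-(3,5-dimethoxyphenyl)decyl]-2-(nitromethyl)-2H-pyran 10 (not isolated), via (2Z,4Z)-3-[10-(3,5-dimethoxyphenyl)decyl]-6-nitrohexa-2,4-dienal 11 (not isolated), via 3-[10-(3,5-dimethoxyphenyl)decyl]-6-nitrocyclohexa-2,4-dien-1-ol 12 (not isolated)
Conditions: 9 (10 equiv), KOtBu (2.2 equiv), tBuOH/THF, 0 °C; then 8 in MeNO2, 0 to 60 °C
Reagents that add atoms: none
Why: Proposed new method: the preformed potassium nitronate of 9 should add to C2 of the pyrylium ring of 8, the 2H-pyran 10 should open by a thermal oxa-6π electrocyclic reaction to the dienal 11, and the nitronate carbon of 11 should close onto the aldehyde carbon in an intramolecular Henry reaction to 12, which aromatises by loss of water, so that the ring oxygen leaves as water and the nitromethane carbon becomes the para carbon of ring B. The closest known reaction type is the conversion of 2,4,6-trisubstituted pyrylium salts into nitrobenzenes with nitromethane and KOtBu; a salt with free C2 and C6 positions and a primary alkyl chain at C4 lies outside what has been shown, hence the label. Ring B closes in the 6-exo-trig mode (the attacked C=O is exocyclic to the forming ring), the two bonds made are those from the new para carbon to the two meta carbons, and the stereocentres of 10 and 12 are transient so none remains. The step needs attack at C2 and not at C4, which the alkyl group at C4 secures because a C4 adduct is hindered and can only revert, and it needs a cisoid dienal, whose 2Z double bond is fixed by its origin in the ring while the 4,5 double bond can equilibrate through the delocalised nitronate–dienolate. Preforming the nitronate in excess nitromethane keeps free alkoxide away from C2, and the excess nitromethane serves as the proton source that returns any 4-alkylidene-4H-pyran formed by deprotonation at chain carbon C10 to the cation.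

Step 4
Reactants: 13 1,3-dimethoxy-5-[10-(4-nitrophenyl)decyl]benzene
Product: 14 4-[10-(3,5-dimethoxyphenyl)decyl]aniline
Conditions: H2 (1 atm), 10% Pd/C, EtOAc/EtOH, rt
Reagents that add atoms: none
Why: Catalytic hydrogenation over Pd/C reduces an aromatic nitro group to the aniline, and the aryl methyl ethers and the saturated chain offer nothing else reducible under these conditions.

Step 5
Reactants: 14 4-[10-(3,5-dimethoxyphenyl)decyl]aniline
Product: 16 1,3-dimethoxy-5-(10-phenyldecyl)benzene, via 4-[10-(3,5-dimethoxyphenyl)decyl]benzenediazonium chloride 15 (not isolated)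
Conditions: NaNO2, aq. HCl, AcOH/THF, 0 °C; then 50% aq. H3PO2, 0 °C to rt
Reagents that add atoms: sodium nitrite, [Na+].[O-]N=O (its nitrogen is kept only in intermediate 15); hydrogen chloride, Cl (chloride of intermediate 15); only hydrogen is added to 16
Why: Diazotisation followed by reduction with hypophosphorous acid (hydrodediazoniation, the classical deamination of anilines) should replace the diazonium group by hydrogen through an aryl radical that sits para to the chain and far from any abstractable chain hydrogen, while the weakly electrophilic 4-alkylbenzenediazonium ion should not couple with ring A in cold acid.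

**Compound list**

1 | 1-bromo-3,5-dimethoxybenzene | COc1cc(Br)cc(OC)c1 | starting material
2 | 1,10-dibromodecane | BrCCCCCCCCCCBr | starting material
3 | 3,5-dimethoxyphenylmagnesium bromide | COc1cc([Mg]Br)cc(OC)c1 | intermediate (not isolated)
4 | 1-(10-bromodecyl)-3,5-dimethoxybenzene | COc1cc(CCCCCCCCCCBr)cc(OC)c1 | intermediate
5 | 4H-pyran-4-one | O=c1ccocc1 | starting material
6 | [10-(3,5-dimethoxyphenyl)decyl]magnesium bromide | COc1cc(CCCCCCCCCC[Mg]Br)cc(OC)c1 | intermediate (not isolated)
7 | bromomagnesium 4-[10-(3,5-dimethoxyphenyl)decyl]-4H-pyran-4-olate | COc1cc(CCCCCCCCCCC2(O[Mg]Br)C=COC=C2)cc(OC)c1 | intermediate (not isolated)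
8 | 4-[10-(3,5-dimethoxyphenyl)decyl]pyrylium tetrafluoroborate | COc1cc(CCCCCCCCCCc2cc[o+]cc2)cc(OC)c1.F[B-](F)(F)F | intermediate
9 | nitromethane | C[N+](=O)[O-] | starting material
10 | 4-[10-(3,5-dimethoxyphenyl)decyl]-2-(nitromethyl)-2H-pyran (racemic at C2, centre lost later) | COc1cc(CCCCCCCCCCC2=CC(C[N+](=O)[O-])OC=C2)cc(OC)c1 | intermediate (not isolated)
11 | (2Z,4Z)-3-[10-(3,5-dimethoxyphenyl)decyl]-6-nitrohexa-2,4-dienal (the geometry that closes; in equilibrium with its 4E isomer through the nitronate) | O=C/C=C(CCCCCCCCCCc1cc(OC)cc(OC)c1)\C=C/C[N+](=O)[O-] | intermediate (not isolated)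
12 | 3-[10-(3,5-dimethoxyphenyl)decyl]-6-nitrocyclohexa-2,4-dien-1-ol (diastereomer mixture, both centres lost on dehydration) | OC1C=C(CCCCCCCCCCc2cc(OC)cc(OC)c2)C=CC1[N+](=O)[O-] | intermediate (not isolated)
13 | 1,3-dimethoxy-5-[10-(4-nitrophenyl)decyl]benzene | COc1cc(CCCCCCCCCCc2ccc([N+](=O)[O-])cc2)cc(OC)c1 | intermediate
14 | 4-[10-(3,5-dimethoxyphenyl)decyl]aniline | COc1cc(CCCCCCCCCCc2ccc(N)cc2)cc(OC)c1 | intermediate
15 | 4-[10-(3,5-dimethoxyphenyl)decyl]benzenediazonium chloride | COc1cc(CCCCCCCCCCc2ccc([N+]#N)cc2)cc(OC)c1.[Cl-] | intermediate (not isolated)
16 | 1,3-dimethoxy-5-(10-phenyldecyl)benzene | COc1cc(CCCCCCCCCCc2ccccc2)cc(OC)c1 | target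

**Step count and risks**

Total step count: 5. Longest linear sequence: 5 steps, from 1 to 16.

Steps most likely to fail:

1. Step 3 (the proposed new method). The C2 adduct may open to the nitro dienal and be consumed by polymerisation or by a second nitronate addition before it closes. Traces of alkoxide or hydroxide may attack the unsubstituted C2 position and open the ring to a glutaconaldehyde. Deprotonation at chain carbon C10 may drain the cation as the alkylidenepyran. The fallback uses known chemistry, sets out from bromide 4 and comes back at target 16. Bromide 4 is coupled with phenylmagnesium bromide under Li2CuCl4 catalysis in THF at 0 °C, the same copper-catalysed Grignard–alkyl bromide coupling as in step 1. This forms the ring B–C10 bond directly and makes steps 4 and 5 unnecessary; it makes no compound outside the list (F0).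

2. Step 2. The Grignard reagent may add in conjugate fashion at C2 of the pyranone in competition with carbonyl addition. The unsubstituted pyrylium ring may also be opened hydrolytically, or attacked by the electron-rich ring A of a second molecule, during isolation. The fallback sets out from 4 (through its Grignard reagent 6) and comes back at 8. Kumada coupling of 6 with 4-bromopyridine (freshly freed from its hydrochloride; Ni(dppp)Cl2, THF) should give 4-[10-(3,5-dimethoxyphenyl)decyl]pyridine F1. The sulfur trioxide–1,4-dioxane complex should convert it into 4-[10-(3,5-dimethoxyphenyl)decyl]pyridinium-1-sulfonate F2. Cold aqueous NaOH should open the ring to the glutaconaldehyde enolate sodium (1E,3E)-3-[10-(3,5-dimethoxyphenyl)decyl]-5-oxopenta-1,3-dien-1-olate F3, and HBF4 in Et2O should close it with loss of water to the pyrylium salt 8.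

3. Step 5. Diazotisation of the lipophilic aniline may be slow and heterogeneous. The diazonium ion may undergo azo coupling with ring A of a second molecule or hydrolysis to the phenol before the hydrogen transfer takes place. The fallback sets out from nitroarene 13 and comes back at 16, bypassing 14 and 15. It is the palladium-catalysed reductive denitration of a nitroarene (Pd(acac)2, BrettPhos, K3PO4, 2-propanol as hydride source, 1,4-dioxane, 130 °C), which cleaves the C–NO2 bond directly. It makes no compound outside the list (F0).

**Further compounds**

F0 | step 3 | none | none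
F1 | step 2 | 4-[10-(3,5-dimethoxyphenyl)decyl]pyridine | COc1cc(CCCCCCCCCCc2ccncc2)cc(OC)c1
F2 | step 2 | 4-[10-(3,5-dimethoxyphenyl)decyl]pyridinium-1-sulfonate | COc1cc(CCCCCCCCCCc2cc[n+](S(=O)(=O)[O-])cc2)cc(OC)c1
F3 | step 2 | sodium (1E,3E)-3-[10-(3,5-dimethoxyphenyl)decyl]-5-oxopenta-1,3-dien-1-olate | [Na+].[O-]/C=C/C(CCCCCCCCCCc1cc(OC)cc(OC)c1)=C/C=O
F0 | step 5 | none | none
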